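## Retrosynthetic overview

1. Ring C (O1–C2) is closed last by Mitsunobu etherification of the C8a phenol onto the C2 primary alcohol, after the C8 hydroxymethyl group has been oxidised to the aldehyde; the ring B phenols travel as MOM ethers.
2. The strategy rests on ring A: a benzene ring substituted at five of its six positions (only C6 carries H), with three different oxygens (C5 OMe, C7 OH, C8a ring oxygen) and carbon substituents at C4a and C8. It is made by benzannulation of a 2-alkyl-3-methoxycyclobutenone (C4a, C5, C6, C7) with a siloxyalkyne (C8, C8a), forming C7–C8 and C4a–C8a and re-forming C6–C7.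
3. The cyclobutenone comes from ketene and a methoxyalkyne, itself made from a primary bromide and lithium methoxyacetylide; the siloxyalkyne comes from silyl-protected propargyl alcohol.
4. The only stereocentre, C3, is set by catalytic enantioselective opening of an achiral 3-aryloxetane with TMSBr; ring B is built from resorcinol by two directed ortho-lithiations and joined to 3-iodooxetane by nickel catalysis.
5. Ring order: ring B (from resorcinol), ring A (annulation), ring C (Mitsunobu).

Key step: step 10

Assumption: the target is the (3R) enantiomer encoded in the SMILES; the sense of induction of the squaramide with this ortho-substituted aryloxetane has to be confirmed on the first run, and the catalyst enantiomer that gives the (R)-bromohydrin is the one meant.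

Abbreviations used in names:
- Ar = 2,4-bis(methoxymethoxy)-3-(3-methylbut-2-en-1-yl)phenyl
- MOM = methoxymethyl; TBS = tert-butyldimethylsilyl; TIPS = triisopropylsilyl
- SQ = 3-{[3,5-bis(trifluoromethyl)phenyl]amino}-4-({3,3-dimethyl-1-oxo-1-[2-(phenanthren-9-yl)pyrrolidin-1-yl]butan-2-yl}amino)cyclobut-3-ene-1,2-dione, as the unlike (u) diastereomer of the appropriate handedness

## Route

Step 1
Reactants: 1 resorcinol
Product: 2 1,3-bis(methoxymethoxy)benzene
Conditions: MOMCl (2.5 equiv), i-Pr2NEt, CH2Cl2, 0 °C → rt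
Reagents that add atoms: chloromethyl methyl ether, COCCl
Why: Double O-alkylation of the phenols (Williamson-type ether synthesis with a reactive α-chloro ether) should install the two MOM groups, which direct both later lithiations and are removed in the last step.

Step 2
Reactants: 2 1,3-bis(methoxymethoxy)benzene; 3 prenyl bromide
Product: 5 1,3-bis(methoxymethoxy)-2-(3-methylbut-2-en-1-yl)benzene, via aryllithium 4 (not isolated)
Conditions: n-BuLi, THF, 0 °C; then CuI (10 mol %), 3, −20 °C → rt
Reagents that add atoms: none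
Why: Directed ortho-metalation takes place at the carbon flanked by both OMOM groups, and copper-catalysed allylation of the aryllithium with the primary allylic bromide should give the linear prenyl arene.

Step 3
Reactants: 5 1,3-bis(methoxymethoxy)-2-(3-methylbut-2-en-1-yl)benzene
Product: 7 1-iodo-2,4-bis(methoxymethoxy)-3-(3-methylbut-2-en-1-yl)benzene, via aryllithium 6 (not isolated)
Conditions: n-BuLi, TMEDA, THF, −20 → 0 °C; then ICH2CH2I, −78 °C → rt
Reagents that add atoms: 1,2-diiodoethane, ICCI
Why: A second directed ortho-metalation can only occur at the two equivalent ring positions next to an OMOM group, and iodination of the aryllithium with 1,2-diiodoethane (no free iodine, so the prenyl alkene is left alone) should give the aryl iodide.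

Step 4
Reactants: 7 1-iodo-2,4-bis(methoxymethoxy)-3-(3-methylbut-2-en-1-yl)benzene; 8 3-iodooxetane
Product: 9 3-Ar-oxetane
Conditions: NiI2 (10 mol %), 4,4′-di-tert-butyl-2,2′-bipyridine (10 mol %), pyridine (cat.), Zn, DMPU, 60 °C
Reagents that add atoms: none
Why: Nickel-catalysed reductive cross-electrophile coupling (oxidative addition of the aryl iodide to low-valent nickel, capture of the oxetan-3-yl radical formed from the alkyl iodide, reductive elimination) should join the sp2 and sp3 carbons without a basic organometallic reagent.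

Step 5
Reactants: 9 3-Ar-oxetane
Product: 11 (2R)-3-bromo-2-Ar-propan-1-ol, via silyl ether 10 (not isolated)
Conditions: TMSBr (1.2 equiv), SQ (5 mol %), t-BuOMe, −80 °C; then K2CO3 (cat.), MeOH, 0 °C
Reagents that add atoms: bromotrimethylsilane, C[Si](C)(C)Br
Why: Catalytic enantioselective desymmetrising ring opening of a 3-aryloxetane: the squaramide binds bromide, the silyl group activates the strained ring oxygen, and catalyst-bound bromide attacks one of the two enantiotopic CH2 groups, which sets C3 as (R) under catalyst control, while the low temperature and the higher basicity of the oxetane oxygen should spare the MOM acetals; methanolysis of the TMS ether in the work-up frees the alcohol.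

Step 6
Reactants: 11 (2R)-3-bromo-2-Ar-propan-1-ol
Product: 12 [(2R)-3-bromo-2-Ar-propoxy](tert-butyl)dimethylsilane
Conditions: TBSCl, imidazole, CH2Cl2, 0 °C → rt
Reagents that add atoms: tert-butyldimethylsilyl chloride, CC(C)(C)[Si](C)(C)Cl
Why: Imidazole-promoted silylation of the primary alcohol gives a silyl ether that should tolerate the acetylide, ketene and annulation steps and is cleaved by fluoride together with the other silyl groups in step 11.

Step 7
Reactants: 12 [(2R)-3-bromo-2-Ar-propoxy](tert-butyl)dimethylsilane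
Product: 13 tert-butyl{[(2R)-2-Ar-5-methoxypent-4-yn-1-yl]oxy}dimethylsilane
Conditions: ClCH2CH(OMe)2, LiNEt2 (3 equiv), THF, 0 °C; then 12, DMPU, −40 → 0 °C
Reagents that add atoms: chloroacetaldehyde dimethyl acetal, COC(OC)CCl (converted in the flask into lithium methoxyacetylide, [Li]C#COC)
Why: SN2 alkylation of a lithium alkoxyacetylide by the primary bromide in a dipolar cosolvent should form the C4–alkyne bond; the stereocentre is next to the reacting carbon and is not touched, and the low temperature is meant to hold back E2 elimination across the benzylic C–H.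

Step 8
Reactants: 13 tert-butyl{[(2R)-2-Ar-5-methoxypent-4-yn-1-yl]oxy}dimethylsilane
Product: 14 2-{(2R)-2-Ar-3-[(TBS)oxy]propyl}-3-methoxycyclobut-2-en-1-one
Conditions: ketene (gas, excess), CH2Cl2, 0 °C → rt
Reagents that add atoms: ketene, C=C=O
Why: Thermal (2+2) cycloaddition of ketene with an electron-rich alkoxyalkyne, in which the nucleophilic alkyl-bearing alkyne carbon bonds to the ketene carbonyl carbon, should give the 2-alkyl-3-methoxycyclobutenone as a single regioisomer.

Step 9
Reactants: 15 tert-butyldimethyl(prop-2-yn-1-yloxy)silane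
Product: 18 3-[(TBS)oxy]-1-[(TIPS)oxy]prop-1-yne, via lithium acetylide 16 (not isolated), via lithium ynolate 17 (not isolated)
Conditions: n-BuLi, THF, −78 °C; LiOOt-Bu (from t-BuOOH, LiN(SiMe3)2), −78 → 0 °C; TIPSOTf, −78 °C
Reagents that add atoms: tert-butyl hydroperoxide, CC(C)(C)OO; triisopropylsilyl trifluoromethanesulfonate, CC(C)[Si](C(C)C)(C(C)C)OS(=O)(=O)C(F)(F)F
Why: Oxidation of a lithium acetylide by lithium tert-butyl peroxide gives the lithium ynolate, and its O-silylation with the bulky silyl triflate is the established route from a terminal alkyne to a triisopropylsiloxyalkyne.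

Step 10
Reactants: 14 2-{(2R)-2-Ar-3-[(TBS)oxy]propyl}-3-methoxycyclobut-2-en-1-one; 18 3-[(TBS)oxy]-1-[(TIPS)oxy]prop-1-yne
Product: 23 2-{[(TBS)oxy]methyl}-4-{(2R)-2-Ar-3-[(TBS)oxy]propyl}-5-methoxy-3-[(TIPS)oxy]phenol, via vinylketene 19 (not isolated), via vinylcyclobutenone 20 (not isolated), via dienylketene 21 (not isolated), via cyclohexadienone 22 (not isolated)
Conditions: 18 (1.5 equiv), hν (300 nm), toluene, 25 °C; then 110 °C
Reagents that add atoms: none
Why: Proposed new method: light should open cyclobutenone 14, a vinylogous ester expected to resist purely thermal 4π opening, to vinylketene 19, whose electrophilic ketene carbon is attacked by the nucleophilic alkyne carbon bearing CH2OTBS in a (2+2) cycloaddition that gives 20 (forming C7–C8 and C4a–C8a), after which heating opens 20 to dienylketene 21, 6π electrocyclisation gives dienone 22 and tautomerisation gives phenol 23. The closest known reaction type is the Danheiser benzannulation of alkyl-substituted cyclobutenones with siloxyalkynes to resorcinol monosilyl ethers, together with the known photochemical opening of cyclobutenones to vinylketenes; what has not been shown is a 3-alkoxycyclobutenone as the vinylketene source, although the 3-silyloxy-4-vinylcyclobutenone 20 is of the type that opens readily in every such annulation. Ring A is closed by thermal 6π electrocyclic ring closure of 21, which re-forms the C6–C7 bond broken in the first ring opening. No stereocentre is created (the quaternary carbon of 20 is lost again on ring opening) and the existing C3 centre, which lies in the side chain away from the reacting π system and has no acidifying neighbour, cannot epimerise under these neutral conditions. The only selectivity needed is regiochemical, and it is fixed by the polarity of the ketene/siloxyalkyne pair and by the connectivity of 14, which together place OH at C7, CH2OTBS at C8, OTIPS at C8a, the side chain at C4a, OMe at C5 and H at C6.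

Step 11
Reactants: 23 2-{[(TBS)oxy]methyl}-4-{(2R)-2-Ar-3-[(TBS)oxy]propyl}-5-methoxy-3-[(TIPS)oxy]phenol
Product: 24 2-(hydroxymethyl)-4-[(2R)-2-Ar-3-hydroxypropyl]-5-methoxybenzene-1,3-diol
Conditions: TBAF (3.5 equiv), THF, 0 °C; pH 7 buffer work-up; used crude at once
Reagents that add atoms: none
Why: Fluoride-induced desilylation should cleave the aryl TIPS ether and both primary TBS ethers, freeing the C8a phenol and both alcohols; because the electron-rich ortho-hydroxybenzyl alcohol can ionise to a quinone methide, it is oxidised without purification.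

Step 12
Reactants: 24 2-(hydroxymethyl)-4-[(2R)-2-Ar-3-hydroxypropyl]-5-methoxybenzene-1,3-diol
Product: 25 2,6-dihydroxy-3-[(2R)-2-Ar-3-hydroxypropyl]-4-methoxybenzaldehyde
Conditions: MnO2 (activated, excess), EtOAc, rt
Reagents that add atoms: none
Why: MnO2 oxidises benzylic alcohols chemoselectively, so the C8 CH2OH should go to the aldehyde (stabilised by hydrogen bonding to the flanking phenols) while the aliphatic primary alcohol is kept for the ring closure.

Step 13
Reactants: 25 2,6-dihydroxy-3-[(2R)-2-Ar-3-hydroxypropyl]-4-methoxybenzaldehyde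
Product: 26 (3R)-3-Ar-7-hydroxy-5-methoxy-3,4-dihydro-2H-chromene-8-carbaldehyde
Conditions: PPh3, DIAD, THF (0.01 M), 0 °C → rt
Reagents that add atoms: none
Why: Intramolecular Mitsunobu etherification should close ring C by 6-exo-tet displacement at the activated primary carbon by the C8a phenol, the only free hydroxyl ortho to the side chain (C5 is methylated and the C7 hydroxyl is para to C4a); the reacting carbon is not stereogenic, so the (R) centre is carried through unchanged.

Step 14
Reactants: 26 (3R)-3-Ar-7-hydroxy-5-methoxy-3,4-dihydro-2H-chromene-8-carbaldehyde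
Product: 27 (3R)-3-[2,4-dihydroxy-3-(3-methylbut-2-en-1-yl)phenyl]-7-hydroxy-5-methoxy-3,4-dihydro-2H-chromene-8-carbaldehyde
Conditions: HCl (3 M aq.), MeOH, 40 °C
Reagents that add atoms: none
Why: Acid-catalysed acetal methanolysis (MOM ether cleavage) should free the two ring B phenols under conditions mild enough that cyclisation of the prenyl group onto the neighbouring phenols does not compete, and the ring C ether and the C3 centre are inert to dilute acid.

## Compound list

1 | resorcinol (benzene-1,3-diol) | Oc1cccc(O)c1 | starting material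
2 | 1,3-bis(methoxymethoxy)benzene | COCOc1cccc(OCOC)c1 | intermediate
3 | prenyl bromide (1-bromo-3-methylbut-2-ene) | CC(C)=CCBr | starting material
4 | 2,6-bis(methoxymethoxy)phenyllithium (not isolated) | [Li]c1c(OCOC)cccc1OCOC | intermediate
5 | 1,3-bis(methoxymethoxy)-2-(3-methylbut-2-en-1-yl)benzene | COCOc1cccc(OCOC)c1CC=C(C)C | intermediate
6 | 2,4-bis(methoxymethoxy)-3-(3-methylbut-2-en-1-yl)phenyllithium (not isolated) | [Li]c1ccc(OCOC)c(CC=C(C)C)c1OCOC | intermediate
7 | 1-iodo-2,4-bis(methoxymethoxy)-3-(3-methylbut-2-en-1-yl)benzene | Ic1ccc(OCOC)c(CC=C(C)C)c1OCOC | intermediate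
8 | 3-iodooxetane | IC1COC1 | starting material
9 | 3-[2,4-bis(methoxymethoxy)-3-(3-methylbut-2-en-1-yl)phenyl]oxetane | C1OCC1c1ccc(OCOC)c(CC=C(C)C)c1OCOC | intermediate
10 | [(2R)-3-bromo-2-Ar-propoxy]trimethylsilane (not isolated) | BrC[C@H](c1ccc(OCOC)c(CC=C(C)C)c1OCOC)CO[Si](C)(C)C | intermediate
11 | (2R)-3-bromo-2-Ar-propan-1-ol | BrC[C@H](c1ccc(OCOC)c(CC=C(C)C)c1OCOC)CO | intermediate
12 | [(2R)-3-bromo-2-Ar-propoxy](tert-butyl)dimethylsilane | BrC[C@H](c1ccc(OCOC)c(CC=C(C)C)c1OCOC)CO[Si](C)(C)C(C)(C)C | intermediate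
13 | tert-butyl{[(2R)-2-Ar-5-methoxypent-4-yn-1-yl]oxy}dimethylsilane | COC#CC[C@H](c1ccc(OCOC)c(CC=C(C)C)c1OCOC)CO[Si](C)(C)C(C)(C)C | intermediate
14 | 2-{(2R)-2-Ar-3-[(TBS)oxy]propyl}-3-methoxycyclobut-2-en-1-one | COC1=C(C[C@H](c2ccc(OCOC)c(CC=C(C)C)c2OCOC)CO[Si](C)(C)C(C)(C)C)C(=O)C1 | intermediate
15 | tert-butyldimethyl(prop-2-yn-1-yloxy)silane | C#CCO[Si](C)(C)C(C)(C)C | starting material
16 | lithium 3-[(TBS)oxy]prop-1-yn-1-ide (not isolated) | [Li]C#CCO[Si](C)(C)C(C)(C)C | intermediate
17 | lithium 3-[(TBS)oxy]prop-1-yn-1-olate (not isolated) | [Li]OC#CCO[Si](C)(C)C(C)(C)C | intermediate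
18 | 3-[(TBS)oxy]-1-[(TIPS)oxy]prop-1-yne | CC(C)(C)[Si](C)(C)OCC#CO[Si](C(C)C)(C(C)C)C(C)C | intermediate
19 | 2-{(2R)-2-Ar-3-[(TBS)oxy]propyl}-3-methoxybuta-1,3-dien-1-one (vinylketene, not isolated) | C=C(OC)C(=C=O)C[C@H](c1ccc(OCOC)c(CC=C(C)C)c1OCOC)CO[Si](C)(C)C(C)(C)C | intermediate
20 | 2-{[(TBS)oxy]methyl}-4-{(2R)-2-Ar-3-[(TBS)oxy]propyl}-4-(1-methoxyethenyl)-3-[(TIPS)oxy]cyclobut-2-en-1-one, both epimers at ring C4 (not isolated) | O=C1C(CO[Si](C)(C)C(C)(C)C)=C(O[Si](C(C)C)(C(C)C)C(C)C)C1(C(OC)=C)C[C@H](c2ccc(OCOC)c(CC=C(C)C)c2OCOC)CO[Si](C)(C)C(C)(C)C | intermediate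
21 | 2-{[(TBS)oxy]methyl}-4-{(2R)-2-Ar-3-[(TBS)oxy]propyl}-5-methoxy-3-[(TIPS)oxy]hexa-1,3,5-trien-1-one, ketene-bearing carbon and methoxyvinyl group cis across C3=C4 (not isolated) | O=C=C(CO[Si](C)(C)C(C)(C)C)/C(O[Si](C(C)C)(C(C)C)C(C)C)=C(\C(OC)=C)C[C@H](c1ccc(OCOC)c(CC=C(C)C)c1OCOC)CO[Si](C)(C)C(C)(C)C | intermediate
22 | 2-{[(TBS)oxy]methyl}-4-{(2R)-2-Ar-3-[(TBS)oxy]propyl}-5-methoxy-3-[(TIPS)oxy]cyclohexa-2,4-dien-1-one (not isolated) | O=C1CC(OC)=C(C[C@H](c2ccc(OCOC)c(CC=C(C)C)c2OCOC)CO[Si](C)(C)C(C)(C)C)C(O[Si](C(C)C)(C(C)C)C(C)C)=C1CO[Si](C)(C)C(C)(C)C | intermediate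
23 | 2-{[(TBS)oxy]methyl}-4-{(2R)-2-Ar-3-[(TBS)oxy]propyl}-5-methoxy-3-[(TIPS)oxy]phenol | COc1cc(O)c(CO[Si](C)(C)C(C)(C)C)c(O[Si](C(C)C)(C(C)C)C(C)C)c1C[C@H](c1ccc(OCOC)c(CC=C(C)C)c1OCOC)CO[Si](C)(C)C(C)(C)C | intermediate
24 | 2-(hydroxymethyl)-4-[(2R)-2-Ar-3-hydroxypropyl]-5-methoxybenzene-1,3-diol | COc1cc(O)c(CO)c(O)c1C[C@H](c1ccc(OCOC)c(CC=C(C)C)c1OCOC)CO | intermediate
25 | 2,6-dihydroxy-3-[(2R)-2-Ar-3-hydroxypropyl]-4-methoxybenzaldehyde | COc1cc(O)c(C=O)c(O)c1C[C@H](c1ccc(OCOC)c(CC=C(C)C)c1OCOC)CO | intermediate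
26 | (3R)-3-Ar-7-hydroxy-5-methoxy-3,4-dihydro-2H-chromene-8-carbaldehyde | COc1cc(O)c(C=O)c2c1C[C@H](c1ccc(OCOC)c(CC=C(C)C)c1OCOC)CO2 | intermediate
27 | (3R)-3-[2,4-dihydroxy-3-(3-methylbut-2-en-1-yl)phenyl]-7-hydroxy-5-methoxy-3,4-dihydro-2H-chromene-8-carbaldehyde (CNP0399843.1) | COc1cc(O)c(C=O)c2c1C[C@H](c1ccc(O)c(CC=C(C)C)c1O)CO2 | target

## Step count and risks

Total number of steps: 14. Longest linear sequence: 13 steps (steps 1–8 and 10–14); step 9 is the only branch.

Steps most likely to fail:

1. Step 10 (the untested substrate class). The vinylogous-ester cyclobutenone may resist 4π ring opening even on irradiation, so that the siloxyalkyne is lost first by silyl migration to the silylketene or by acylation of phenolic product.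
   Fallback (known chemistry; ring A is taken from a purchased phloroglucinol aldehyde and attached by sp3–sp2 cross-coupling instead of being annulated; sets out from 12, comes back at 25): 2,4,6-trihydroxybenzaldehyde F1 would be methylated at the non-chelated 4-hydroxyl (Me2SO4, K2CO3, acetone) to 2,6-dihydroxy-4-methoxybenzaldehyde F2. Iodination at one of its two equivalent free positions (N-iodosuccinimide, DMF, 0 °C) would give 2,6-dihydroxy-3-iodo-4-methoxybenzaldehyde F3, and silylation (TBSOTf, 2,6-lutidine, CH2Cl2) would give 2,6-bis[(TBS)oxy]-3-iodo-4-methoxybenzaldehyde F4. Bromide 12 would be converted by zinc insertion (Zn dust, LiCl, THF, 50 °C) into alkylzinc bromide F5, and Negishi coupling of F5 with F4 (Pd(OAc)2, SPhos, THF, 50 °C) should give tris-silyl ether F6. TBAF in THF would then remove the three TBS groups and deliver 25, from which steps 13 and 14 follow unchanged.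

2. Step 7. E2 elimination of HBr across the tertiary benzylic C–H may outpace substitution at the β-branched primary carbon with the strongly basic acetylide.
   Fallback (a soft nucleophile for the substitution, and the cyclobutenone by the acyl chloride/alkoxyalkyne cycloaddition; sets out from 12, comes back at 14): alkylation of sodium dimethyl malonate with 12 (NaH, DMF, 60 °C) would give dimethyl alkylmalonate F7. Krapcho demethoxycarbonylation (LiCl, wet DMSO, 140 °C) would give methyl ester F8, and saponification (LiOH, THF/H2O) carboxylic acid F9. The acid would be converted under neutral conditions (1-chloro-N,N,2-trimethylprop-1-en-1-amine, CH2Cl2) into acid chloride F10. With Et3N in the presence of ethoxyacetylene, F10 should form alkylketene F11 and, by (2+2) cycloaddition, 3-ethoxy-4-alkylcyclobutenone F12. Brief hydrolysis (0.5 M HCl, THF, 0 °C) would give the symmetrical cyclobutane-1,3-dione, present as 3-hydroxy-2-alkylcyclobutenone F13. Because both oxygens of this enol are equivalent, O-methylation with Me3SiCHN2 (MeOH/toluene) can only lead to 14.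

3. Step 5. The silyl bromide may cleave a MOM acetal, the ortho MOM oxygen may open the activated oxetane intramolecularly, or the ortho substituent may erode the enantioselectivity.
   Fallback (enzymatic desymmetrisation of a prochiral diol in place of the oxetane opening; sets out from 7, comes back at 11): copper-catalysed arylation of diethyl malonate with 7 (CuI, 2-picolinic acid, Cs2CO3, dioxane, 60 °C) would give diethyl arylmalonate F14, and LiAlH4 reduction (THF, 0 °C) the prochiral 2-arylpropane-1,3-diol F15. Lipase-catalysed acetylation (Burkholderia cepacia lipase, vinyl acetate, t-BuOMe) should give (S)-monoacetate F16; hydrolysis of the diacetate with the same enzyme gives the opposite sense if that is needed. Appel bromination of the free hydroxyl (CBr4, PPh3, CH2Cl2, 0 °C) would give bromo acetate F17, and methanolysis of the acetate (K2CO3, MeOH, 0 °C) returns the route at 11.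

## Further compounds

F1 | step 10 | 2,4,6-trihydroxybenzaldehyde (purchased) | O=Cc1c(O)cc(O)cc1O
F2 | step 10 | 2,6-dihydroxy-4-methoxybenzaldehyde | COc1cc(O)c(C=O)c(O)c1
F3 | step 10 | 2,6-dihydroxy-3-iodo-4-methoxybenzaldehyde | COc1cc(O)c(C=O)c(O)c1I
F4 | step 10 | 2,6-bis[(TBS)oxy]-3-iodo-4-methoxybenzaldehyde | COc1cc(O[Si](C)(C)C(C)(C)C)c(C=O)c(O[Si](C)(C)C(C)(C)C)c1I
F5 | step 10 | {(2R)-2-Ar-3-[(TBS)oxy]propyl}zinc bromide (configuration as in 12) | Br[Zn]C[C@H](c1ccc(OCOC)c(CC=C(C)C)c1OCOC)CO[Si](C)(C)C(C)(C)C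
F6 | step 10 | 2,6-bis[(TBS)oxy]-3-{(2R)-2-Ar-3-[(TBS)oxy]propyl}-4-methoxybenzaldehyde | COc1cc(O[Si](C)(C)C(C)(C)C)c(C=O)c(O[Si](C)(C)C(C)(C)C)c1C[C@H](c1ccc(OCOC)c(CC=C(C)C)c1OCOC)CO[Si](C)(C)C(C)(C)C
F7 | step 7 | dimethyl 2-{(2R)-2-Ar-3-[(TBS)oxy]propyl}propanedioate | COC(=O)C(C[C@H](c1ccc(OCOC)c(CC=C(C)C)c1OCOC)CO[Si](C)(C)C(C)(C)C)C(=O)OC
F8 | step 7 | methyl (4R)-4-Ar-5-[(TBS)oxy]pentanoate | COC(=O)CC[C@H](c1ccc(OCOC)c(CC=C(C)C)c1OCOC)CO[Si](C)(C)C(C)(C)C
F9 | step 7 | (4R)-4-Ar-5-[(TBS)oxy]pentanoic acid | OC(=O)CC[C@H](c1ccc(OCOC)c(CC=C(C)C)c1OCOC)CO[Si](C)(C)C(C)(C)C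
F10 | step 7 | (4R)-4-Ar-5-[(TBS)oxy]pentanoyl chloride | ClC(=O)CC[C@H](c1ccc(OCOC)c(CC=C(C)C)c1OCOC)CO[Si](C)(C)C(C)(C)C
F11 | step 7 | (4R)-4-Ar-5-[(TBS)oxy]pent-1-en-1-one (alkylketene) | O=C=CC[C@H](c1ccc(OCOC)c(CC=C(C)C)c1OCOC)CO[Si](C)(C)C(C)(C)C
F12 | step 7 | 3-ethoxy-4-{(2R)-2-Ar-3-[(TBS)oxy]propyl}cyclobut-2-en-1-one, both epimers at ring C4 | CCOC1=CC(=O)C1C[C@H](c2ccc(OCOC)c(CC=C(C)C)c2OCOC)CO[Si](C)(C)C(C)(C)C
F13 | step 7 | 3-hydroxy-2-{(2R)-2-Ar-3-[(TBS)oxy]propyl}cyclobut-2-en-1-one | OC1=C(C[C@H](c2ccc(OCOC)c(CC=C(C)C)c2OCOC)CO[Si](C)(C)C(C)(C)C)C(=O)C1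
F14 | step 5 | diethyl 2-Ar-propanedioate | CCOC(=O)C(c1ccc(OCOC)c(CC=C(C)C)c1OCOC)C(=O)OCC
F15 | step 5 | 2-Ar-propane-1,3-diol | OCC(CO)c1ccc(OCOC)c(CC=C(C)C)c1OCOC
F16 | step 5 | (2S)-3-hydroxy-2-Ar-propyl acetate | OC[C@H](c1ccc(OCOC)c(CC=C(C)C)c1OCOC)COC(C)=O
F17 | step 5 | (2R)-3-bromo-2-Ar-propyl acetate | BrC[C@H](c1ccc(OCOC)c(CC=C(C)C)c1OCOC)COC(C)=O
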